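**Plan**

- Feature used: C3 of the tetralin carries two one-carbon arms, the ring CH2 (C4) and CH2OH, both at the alcohol oxidation level. Joined through one oxygen they form an oxetane on C2, a ring absent from the target, whose two CH2 groups are diastereotopic. C4a of ring A (the fused ring) lies para to the C7 oxygen.
- Retrosynthesis: remove the phenol protecting groups; cut C4–C4a (aryl carbon to benzylic CH2) back to oxetane 14; cut the coumarate ester C–O bond and the ring B acetate; open an oxetane C–O bond to a 1,3-diol and take this back to a malonate; cut C2–C3 (aldehyde α-carbon to malonate carbon); cut the C1–aryl bond of ring A to a cinnamaldehyde and an arylboronic acid.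
- Forward: the chain is joined first (C1–aryl by conjugate arylation, then C2–C3 by α-alkylation), the temporary oxetane is closed, the p-coumaroyl ester is attached, and the carbocycle closes last by attack of ring A on the oxetane.
- Stereochemistry: C1 from a chiral diene–rhodium catalyst and C2 from a chiral imidazolidinone, both catalyst-controlled because the two aryl groups on C1 differ only by an OH/OMe swap and give no substrate bias. C3 is set in the ring closure, where a chair transition state selects one oxetane CH2.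

Key step: step 9

Remark: locants C1–C4, C4a and C7 are those of the tetrahydronaphthalene of the target and are used for the same carbons in open-chain intermediates. The facial sense of the catalysts in steps 2 and 3 is assumed to follow their behaviour with simple β-aryl enals and linear aldehydes; the antipodal catalyst is used if a test run shows the opposite sense.

**Route**

Step 1
Reactants: 1 (E)-3-(4-hydroxy-3-methoxyphenyl)prop-2-enal (coniferaldehyde)
Product: 2 (E)-3-[3-methoxy-4-(triisopropylsilyloxy)phenyl]prop-2-enal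
Conditions: TIPSCl (1.2 equiv), imidazole (2.5 equiv), DMF, 0 → 23 °C
Reagents that add atoms: triisopropylsilyl chloride, CC(C)[Si](Cl)(C(C)C)C(C)C
Why: Phenol silylation masks the vinylogously acidic phenol, whose phenolate would shut down the conjugate addition, with a group that should survive base, hydride and organolithium reagents.

Step 2
Reactants: 2 (E)-3-[3-methoxy-4-(triisopropylsilyloxy)phenyl]prop-2-enal; 3 [3-(benzyloxy)-4-methoxyphenyl]boronic acid
Product: 4 (3S)-3-[3-(benzyloxy)-4-methoxyphenyl]-3-[3-methoxy-4-(triisopropylsilyloxy)phenyl]propanal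
Conditions: 3 (1.5 equiv), [RhCl(C2H4)2]2 (1.5 mol %), (S,S)-Ph-bod* [(1S,4S)-2,5-diphenylbicyclo[2.2.2]octa-2,5-diene] (3.3 mol %), KOH (0.3 equiv), 1,4-dioxane/H2O 10:1, 30 °C
Reagents that add atoms: none
Why: Hayashi–Miyaura reaction, in which the aryl–rhodium species formed by transmetalation adds 1,4 to the enal (diene ligands suppress 1,2-addition) and the chiral diene selects the enal face, setting C1 as drawn.

Step 3
Reactants: 4 (3S)-3-[3-(benzyloxy)-4-methoxyphenyl]-3-[3-methoxy-4-(triisopropylsilyloxy)phenyl]propanal; 5 diethyl 2-bromopropanedioate (diethyl bromomalonate)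
Product: 6 diethyl 2-[(2R,3S)-3-[3-(benzyloxy)-4-methoxyphenyl]-3-[3-methoxy-4-(triisopropylsilyloxy)phenyl]-1-oxopropan-2-yl]propanedioate
Conditions: 5 (1.5 equiv), (2R,5S)-2-tert-butyl-3,5-dimethylimidazolidin-4-one·TfOH (20 mol %), Ru(bpy)3Cl2 (0.5 mol %), 2,6-lutidine (2 equiv), DMF, blue LEDs, 23 °C
Reagents that add atoms: none
Why: Photoredox/enamine α-alkylation of an aldehyde, in which the electrophilic malonyl radical from reduction of 5 adds to the chiral enamine on the face left open by the tert-butyl group, so C2 is set by the catalyst and not by C1.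

Step 4
Reactants: 6 diethyl 2-[(2R,3S)-3-[3-(benzyloxy)-4-methoxyphenyl]-3-[3-methoxy-4-(triisopropylsilyloxy)phenyl]-1-oxopropan-2-yl]propanedioate
Product: 7 diethyl 2-[(2R,3S)-3-[3-(benzyloxy)-4-methoxyphenyl]-1-[(tert-butyldimethylsilyl)oxy]-3-[3-methoxy-4-(triisopropylsilyloxy)phenyl]propan-2-yl]propanedioate
Conditions: t-BuMe2SiH (1.5 equiv), [(Ph3P)CuH]6 (1 mol %), toluene, 23 °C
Reagents that add atoms: tert-butyldimethylsilane, CC(C)(C)[SiH](C)C
Why: Copper hydride-catalysed hydrosilylation turns the aldehyde directly into the silyl ether under aprotic conditions, so the γ-hydroxy malonate that would lactonise is never free and the esters are untouched.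

Step 5
Reactants: 7 diethyl 2-[(2R,3S)-3-[3-(benzyloxy)-4-methoxyphenyl]-1-[(tert-butyldimethylsilyl)oxy]-3-[3-methoxy-4-(triisopropylsilyloxy)phenyl]propan-2-yl]propanedioate
Product: 8 2-[(2R,3S)-3-[3-(benzyloxy)-4-methoxyphenyl]-1-[(tert-butyldimethylsilyl)oxy]-3-[3-methoxy-4-(triisopropylsilyloxy)phenyl]propan-2-yl]propane-1,3-diol
Conditions: LiBH4 (4 equiv), THF, 0 → 40 °C
Reagents that add atoms: none
Why: Borohydride reduction of a monosubstituted malonate to the 2-substituted propane-1,3-diol, with a weakly basic hydride that should leave silyl and benzyl ethers intact and limit enolisation.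

Step 6
Reactants: 8 2-[(2R,3S)-3-[3-(benzyloxy)-4-methoxyphenyl]-1-[(tert-butyldimethylsilyl)oxy]-3-[3-methoxy-4-(triisopropylsilyloxy)phenyl]propan-2-yl]propane-1,3-diol
Product: 10 tert-butyl{[(2R,3S)-3-[3-(benzyloxy)-4-methoxyphenyl]-3-[3-methoxy-4-(triisopropylsilyloxy)phenyl]-2-(oxetan-3-yl)propyl]oxy}dimethylsilane, via monotosylate 9 (not isolated)
Conditions: n-BuLi (1.0 equiv), THF, 0 °C; TsCl (1.0 equiv), 0 °C; n-BuLi (1.0 equiv), 0 → 60 °C
Reagents that add atoms: p-toluenesulfonyl chloride, Cc1ccc(cc1)S(Cl)(=O)=O (its atoms are carried by 9 only)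
Why: One-pot monotosylation and intramolecular Williamson etherification (4-exo-tet) is the standard oxetane synthesis from 1,3-diols; either diastereotopic CH2OH may be tosylated because both monotosylates give the same oxetane, and the silyl group on the third oxygen prevents closure to a tetrahydrofuran.

Step 7
Reactants: 10 tert-butyl{[(2R,3S)-3-[3-(benzyloxy)-4-methoxyphenyl]-3-[3-methoxy-4-(triisopropylsilyloxy)phenyl]-2-(oxetan-3-yl)propyl]oxy}dimethylsilane
Product: 11 (2R,3S)-3-[3-(benzyloxy)-4-methoxyphenyl]-3-(4-hydroxy-3-methoxyphenyl)-2-(oxetan-3-yl)propan-1-ol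
Conditions: TBAF (3 equiv), THF, 0 → 23 °C
Reagents that add atoms: none
Why: Fluoride cleaves both the aryl and the alkyl silyl ether, while the oxetane is inert to fluoride and to the alkoxide and phenoxide formed, and the benzyl ether on ring A stays.

Step 8
Reactants: 11 (2R,3S)-3-[3-(benzyloxy)-4-methoxyphenyl]-3-(4-hydroxy-3-methoxyphenyl)-2-(oxetan-3-yl)propan-1-ol; 12 (E)-3-(4-acetoxyphenyl)prop-2-enoic acid
Product: 14 (2R,3S)-3-(4-acetoxy-3-methoxyphenyl)-3-[3-(benzyloxy)-4-methoxyphenyl]-2-(oxetan-3-yl)propyl (E)-3-(4-acetoxyphenyl)prop-2-enoate, via phenol ester 13 (not isolated)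
Conditions: 12 (1.2 equiv), PPh3 (1.3 equiv), DIAD (1.3 equiv), THF, 0 → 23 °C; then Ac2O (3 equiv), Et3N (4 equiv), DMAP (0.1 equiv), 23 °C
Reagents that add atoms: acetic anhydride, CC(=O)OC(C)=O
Why: In the Mitsunobu reaction the carboxylic acid is far more acidic than the phenol and should be the only pronucleophile, so the primary alcohol is esterified selectively under neutral conditions that spare the oxetane; the acetylation that follows caps the ring B phenol with the group that deactivates ring B for step 9.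

Step 9
Reactants: 14 (2R,3S)-3-(4-acetoxy-3-methoxyphenyl)-3-[3-(benzyloxy)-4-methoxyphenyl]-2-(oxetan-3-yl)propyl (E)-3-(4-acetoxyphenyl)prop-2-enoate
Product: 15 [(1S,2R,3R)-1-(4-acetoxy-3-methoxyphenyl)-7-(benzyloxy)-3-(hydroxymethyl)-6-methoxy-1,2,3,4-tetrahydronaphthalen-2-yl]methyl (E)-3-(4-acetoxyphenyl)prop-2-enoate
Conditions: Sc(OTf)3 (10 mol %), CH2Cl2/(CF3)2CHOH 4:1, 0.01 M, 0 → 23 °C
Reagents that add atoms: none
Why: Proposed new method: Sc(OTf)3 binds the oxetane oxygen and C6 of ring A (para to the benzyloxy group, the future C4a) attacks one of the two oxetane CH2 groups from the back in an SN2-like Friedel–Crafts alkylation, after which the arenium ion loses a proton and the scandium alkoxide is protonated to the CH2OH group, so the step is an isomerisation. The closest known reaction types are the Lewis-acid Friedel–Crafts alkylation of arenes by the parent oxetane to 3-arylpropanols, the acid-catalysed intramolecular desymmetrising opening of 3-substituted oxetanes by tethered O, N or S nucleophiles, and epoxy–arene cyclisations; the new element is a tethered arene as nucleophile with substrate-controlled choice between the two CH2 groups. The six-membered carbocycle closes in the 6-exo-tet mode, the breaking C–O bond lying outside the new ring. The new stereocenter C3 is controlled by C1 and C2: backside attack holds the departing CH2O arm anti to the incoming aryl carbon, that is equatorial on the forming chair, and the chair that also keeps the C1 aryl group and the C2 CH2O-ester arm equatorial is reached through only one of the CH2 groups and should give the all-trans (3R) isomer. The step needs ring selectivity, which the substrate secures because ring B is deactivated by its acetate (meta to the competing position) while ring A has an ether oxygen para to the reacting carbon and its other ortho position is crowded by the benzyloxy group; it also needs the arene to outrun the ester carbonyl, which would have to close a seven-membered ring, and high dilution should suppress oligomerisation.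

Step 10
Reactants: 15 [(1S,2R,3R)-1-(4-acetoxy-3-methoxyphenyl)-7-(benzyloxy)-3-(hydroxymethyl)-6-methoxy-1,2,3,4-tetrahydronaphthalen-2-yl]methyl (E)-3-(4-acetoxyphenyl)prop-2-enoate
Product: 16 [(1S,2R,3R)-1-(4-acetoxy-3-methoxyphenyl)-7-hydroxy-3-(hydroxymethyl)-6-methoxy-1,2,3,4-tetrahydronaphthalen-2-yl]methyl (E)-3-(4-acetoxyphenyl)prop-2-enoate
Conditions: BCl3 (3 equiv), C6HMe5 (5 equiv), CH2Cl2, −78 °C; then MeOH, aq. NaHCO3
Reagents that add atoms: none
Why: Lewis-acid debenzylation of an aryl benzyl ether with pentamethylbenzene as a non-basic benzyl cation scavenger works at −78 °C without hydrogen, so the cinnamate double bond, the esters and the methyl ethers should survive.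

Step 11
Reactants: 16 [(1S,2R,3R)-1-(4-acetoxy-3-methoxyphenyl)-7-hydroxy-3-(hydroxymethyl)-6-methoxy-1,2,3,4-tetrahydronaphthalen-2-yl]methyl (E)-3-(4-acetoxyphenyl)prop-2-enoate
Product: 17 [(1S,2R,3R)-7-hydroxy-1-(4-hydroxy-3-methoxyphenyl)-3-(hydroxymethyl)-6-methoxy-1,2,3,4-tetrahydronaphthalen-2-yl]methyl (E)-3-(4-hydroxyphenyl)prop-2-enoate
Conditions: NH4OAc (10 equiv), MeOH/H2O 4:1, 23 °C
Reagents that add atoms: none
Why: Selective solvolysis of aryl acetates, whose phenoxide leaving groups make them far more labile than the alkyl cinnamate, under neutral conditions that should avoid acyl migration to the neighbouring CH2OH.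

**Compound list**

1 | (E)-3-(4-hydroxy-3-methoxyphenyl)prop-2-enal (coniferaldehyde) | COc1cc(/C=C/C=O)ccc1O | starting material
2 | (E)-3-[3-methoxy-4-(triisopropylsilyloxy)phenyl]prop-2-enal | COc1cc(/C=C/C=O)ccc1O[Si](C(C)C)(C(C)C)C(C)C | intermediate
3 | [3-(benzyloxy)-4-methoxyphenyl]boronic acid | COc1ccc(B(O)O)cc1OCc1ccccc1 | starting material
4 | (3S)-3-[3-(benzyloxy)-4-methoxyphenyl]-3-[3-methoxy-4-(triisopropylsilyloxy)phenyl]propanal | COc1cc([C@@H](c2ccc(OC)c(OCc3ccccc3)c2)CC=O)ccc1O[Si](C(C)C)(C(C)C)C(C)C | intermediate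
5 | diethyl 2-bromopropanedioate | CCOC(=O)C(Br)C(=O)OCC | starting material
6 | diethyl 2-[(2R,3S)-3-[3-(benzyloxy)-4-methoxyphenyl]-3-[3-methoxy-4-(triisopropylsilyloxy)phenyl]-1-oxopropan-2-yl]propanedioate | COc1cc([C@@H](c2ccc(OC)c(OCc3ccccc3)c2)[C@H](C(C(=O)OCC)C(=O)OCC)C=O)ccc1O[Si](C(C)C)(C(C)C)C(C)C | intermediate
7 | diethyl 2-[(2R,3S)-3-[3-(benzyloxy)-4-methoxyphenyl]-1-[(tert-butyldimethylsilyl)oxy]-3-[3-methoxy-4-(triisopropylsilyloxy)phenyl]propan-2-yl]propanedioate | COc1cc([C@@H](c2ccc(OC)c(OCc3ccccc3)c2)[C@H](C(C(=O)OCC)C(=O)OCC)CO[Si](C)(C)C(C)(C)C)ccc1O[Si](C(C)C)(C(C)C)C(C)C | intermediate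
8 | 2-[(2R,3S)-3-[3-(benzyloxy)-4-methoxyphenyl]-1-[(tert-butyldimethylsilyl)oxy]-3-[3-methoxy-4-(triisopropylsilyloxy)phenyl]propan-2-yl]propane-1,3-diol | COc1cc([C@@H](c2ccc(OC)c(OCc3ccccc3)c2)[C@H](C(CO)CO)CO[Si](C)(C)C(C)(C)C)ccc1O[Si](C(C)C)(C(C)C)C(C)C | intermediate
9 | mono-p-toluenesulfonate of diol 8 (both epimers at the carbinol-bearing carbon, not isolated) | COc1cc([C@@H](c2ccc(OC)c(OCc3ccccc3)c2)[C@H](C(CO)COS(=O)(=O)c2ccc(C)cc2)CO[Si](C)(C)C(C)(C)C)ccc1O[Si](C(C)C)(C(C)C)C(C)C | intermediate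
10 | tert-butyl{[(2R,3S)-3-[3-(benzyloxy)-4-methoxyphenyl]-3-[3-methoxy-4-(triisopropylsilyloxy)phenyl]-2-(oxetan-3-yl)propyl]oxy}dimethylsilane | COc1cc([C@@H](c2ccc(OC)c(OCc3ccccc3)c2)[C@H](C2COC2)CO[Si](C)(C)C(C)(C)C)ccc1O[Si](C(C)C)(C(C)C)C(C)C | intermediate
11 | (2R,3S)-3-[3-(benzyloxy)-4-methoxyphenyl]-3-(4-hydroxy-3-methoxyphenyl)-2-(oxetan-3-yl)propan-1-ol | COc1cc([C@@H](c2ccc(OC)c(OCc3ccccc3)c2)[C@H](C2COC2)CO)ccc1O | intermediate
12 | (E)-3-(4-acetoxyphenyl)prop-2-enoic acid | CC(=O)Oc1ccc(/C=C/C(=O)O)cc1 | starting material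
13 | (2R,3S)-3-[3-(benzyloxy)-4-methoxyphenyl]-3-(4-hydroxy-3-methoxyphenyl)-2-(oxetan-3-yl)propyl (E)-3-(4-acetoxyphenyl)prop-2-enoate (not isolated) | COc1cc([C@@H](c2ccc(OC)c(OCc3ccccc3)c2)[C@H](C2COC2)COC(=O)/C=C/c2ccc(OC(C)=O)cc2)ccc1O | intermediate
14 | (2R,3S)-3-(4-acetoxy-3-methoxyphenyl)-3-[3-(benzyloxy)-4-methoxyphenyl]-2-(oxetan-3-yl)propyl (E)-3-(4-acetoxyphenyl)prop-2-enoate | COc1cc([C@@H](c2ccc(OC)c(OCc3ccccc3)c2)[C@H](C2COC2)COC(=O)/C=C/c2ccc(OC(C)=O)cc2)ccc1OC(C)=O | intermediate
15 | [(1S,2R,3R)-1-(4-acetoxy-3-methoxyphenyl)-7-(benzyloxy)-3-(hydroxymethyl)-6-methoxy-1,2,3,4-tetrahydronaphthalen-2-yl]methyl (E)-3-(4-acetoxyphenyl)prop-2-enoate | COc1cc([C@H]2c3cc(OCc4ccccc4)c(OC)cc3C[C@@H](CO)[C@@H]2COC(=O)/C=C/c2ccc(OC(C)=O)cc2)ccc1OC(C)=O | intermediate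
16 | [(1S,2R,3R)-1-(4-acetoxy-3-methoxyphenyl)-7-hydroxy-3-(hydroxymethyl)-6-methoxy-1,2,3,4-tetrahydronaphthalen-2-yl]methyl (E)-3-(4-acetoxyphenyl)prop-2-enoate | COc1cc([C@H]2c3cc(O)c(OC)cc3C[C@@H](CO)[C@@H]2COC(=O)/C=C/c2ccc(OC(C)=O)cc2)ccc1OC(C)=O | intermediate
17 | [(1S,2R,3R)-7-hydroxy-1-(4-hydroxy-3-methoxyphenyl)-3-(hydroxymethyl)-6-methoxy-1,2,3,4-tetrahydronaphthalen-2-yl]methyl (E)-3-(4-hydroxyphenyl)prop-2-enoate | COc1cc([C@H]2c3cc(O)c(OC)cc3C[C@@H](CO)[C@@H]2COC(=O)/C=C/c2ccc(O)cc2)ccc1O | target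

**Step count and risks**

Total step count: 11. Longest linear sequence: 11 steps (1 → 17).

Steps most likely to fail:

Step 9. What may go wrong: attack of ring B or of the ester carbonyl on the activated oxetane, cationic oligomerisation of the oxetane, or poor discrimination between the two oxetane CH2 groups. Fallback with known chemistry, in which the reacting carbon is fixed by a halogen instead of by arene electronics: from 14, iodination with N-iodosuccinimide in MeCN at 23 °C should take place on the activated ring A, para to the benzyloxy group, to give (2R,3S)-3-(4-acetoxy-3-methoxyphenyl)-3-[5-(benzyloxy)-2-iodo-4-methoxyphenyl]-2-(oxetan-3-yl)propyl (E)-3-(4-acetoxyphenyl)prop-2-enoate F1. Iodine–lithium exchange under Parham cyclisation conditions (n-BuLi, THF/Et2O, −100 °C, where exchange should outrun addition to the esters), followed by BF3·OEt2 at −100 → −78 °C, should open the oxetane with the aryllithium through the same chair and return 15 after aqueous work-up.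

Step 3. What may go wrong: slow enamine formation from the hindered β,β-diaryl aldehyde, addition of the malonyl radical to the electron-rich arenes, or loss of configuration at C2 by enolisation of the product. Fallback, a two-electron aldol in place of the radical alkylation: from 4, the proline-catalysed direct aldol reaction with diethyl 2-oxopropanedioate (proline enantiomer chosen to give the same C2 sense, CH2Cl2, 23 °C) should give diethyl 2-[(2R,3S)-3-[3-(benzyloxy)-4-methoxyphenyl]-3-[3-methoxy-4-(triisopropylsilyloxy)phenyl]-1-oxopropan-2-yl]-2-hydroxypropanedioate F2. Hydrosilylation of the aldehyde as in step 4 should give diethyl 2-[(2S,3S)-3-[3-(benzyloxy)-4-methoxyphenyl]-1-[(tert-butyldimethylsilyl)oxy]-3-[3-methoxy-4-(triisopropylsilyloxy)phenyl]propan-2-yl]-2-hydroxypropanedioate F3 (same spatial arrangement; the descriptor changes with the priorities). Acetylation (Ac2O, DMAP, Et3N) should give diethyl 2-acetoxy-2-[(2S,3S)-3-[3-(benzyloxy)-4-methoxyphenyl]-1-[(tert-butyldimethylsilyl)oxy]-3-[3-methoxy-4-(triisopropylsilyloxy)phenyl]propan-2-yl]propanedioate F4, and reductive cleavage of the α-acetoxy group with SmI2 (THF/MeOH, −78 °C) should return 7.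

Step 4. What may go wrong: quenching of the copper hydride by the acidic malonate C–H with incomplete conversion, or epimerisation at C2 before the aldehyde is reduced. Fallback, stoichiometric reduction and separate silylation: from 6, NaBH4 in EtOH at −40 °C should give diethyl 2-[(2R,3S)-3-[3-(benzyloxy)-4-methoxyphenyl]-1-hydroxy-3-[3-methoxy-4-(triisopropylsilyloxy)phenyl]propan-2-yl]propanedioate F5, which is silylated at once, before it can lactonise (TBSCl, imidazole, DMF, 0 °C), to return 7.

**Further compounds**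

F1 | step 9 | (2R,3S)-3-(4-acetoxy-3-methoxyphenyl)-3-[5-(benzyloxy)-2-iodo-4-methoxyphenyl]-2-(oxetan-3-yl)propyl (E)-3-(4-acetoxyphenyl)prop-2-enoate | COc1cc([C@@H](c2cc(OCc3ccccc3)c(OC)cc2I)[C@H](C2COC2)COC(=O)/C=C/c2ccc(OC(C)=O)cc2)ccc1OC(C)=O
F2 | step 3 | diethyl 2-[(2R,3S)-3-[3-(benzyloxy)-4-methoxyphenyl]-3-[3-methoxy-4-(triisopropylsilyloxy)phenyl]-1-oxopropan-2-yl]-2-hydroxypropanedioate | COc1cc([C@@H](c2ccc(OC)c(OCc3ccccc3)c2)[C@H](C(O)(C(=O)OCC)C(=O)OCC)C=O)ccc1O[Si](C(C)C)(C(C)C)C(C)C
F3 | step 3 | diethyl 2-[(2S,3S)-3-[3-(benzyloxy)-4-methoxyphenyl]-1-[(tert-butyldimethylsilyl)oxy]-3-[3-methoxy-4-(triisopropylsilyloxy)phenyl]propan-2-yl]-2-hydroxypropanedioate | COc1cc([C@@H](c2ccc(OC)c(OCc3ccccc3)c2)[C@H](C(O)(C(=O)OCC)C(=O)OCC)CO[Si](C)(C)C(C)(C)C)ccc1O[Si](C(C)C)(C(C)C)C(C)C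
F4 | step 3 | diethyl 2-acetoxy-2-[(2S,3S)-3-[3-(benzyloxy)-4-methoxyphenyl]-1-[(tert-butyldimethylsilyl)oxy]-3-[3-methoxy-4-(triisopropylsilyloxy)phenyl]propan-2-yl]propanedioate | COc1cc([C@@H](c2ccc(OC)c(OCc3ccccc3)c2)[C@H](C(OC(C)=O)(C(=O)OCC)C(=O)OCC)CO[Si](C)(C)C(C)(C)C)ccc1O[Si](C(C)C)(C(C)C)C(C)C
F5 | step 4 | diethyl 2-[(2R,3S)-3-[3-(benzyloxy)-4-methoxyphenyl]-1-hydroxy-3-[3-methoxy-4-(triisopropylsilyloxy)phenyl]propan-2-yl]propanedioate | COc1cc([C@@H](c2ccc(OC)c(OCc3ccccc3)c2)[C@H](C(C(=O)OCC)C(=O)OCC)CO)ccc1O[Si](C(C)C)(C(C)C)C(C)C
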